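(The earlier runs and the new flask are simulated for substances that don't exist; the scatter is artificial.)

Time is what I watch in this flask: in the earlier runs, the share of target in target plus isomer of the product starts high and falls as the clock runs. Substrate and reagent are charged with free catalyst, and target and its isomer appear.

common to all: free catalyst 0.40 mM
- autumn: substrate 0.071 M; reagent 0.050 M; run made earlier
- noon: substrate 0.071 M; reagent 0.11 M; run made earlier
- midnight: substrate 0.035 M; reagent 0.0745 M; run made earlier
- flask: substrate 0.071 M; reagent 0.0745 M; time 30 min

| run | time / min | target / % | isomer of the product / % | substrate / % |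
|---|---|---|---|---|
| autumn | 2.50 | 9.8 | 5.2 | 68.3 |
| autumn | 8.00 | 28.5 | 18.7 | 42.2 |
| autumn | 12.0 | 32.7 | 23.9 | 31.5 |
| autumn | 20.0 | 36.9 | 28.6 | 20.9 |
| autumn | 30.0 | 39.2 | 32.7 | 19.0 |
| autumn | 40.0 | 38.5 | 32.3 | 17.3 |
| noon | 6.00 | 28.9 | 18.3 | 39.9 |
| noon | 12.0 | 45.5 | 33.2 | 16.4 |
| noon | 20.0 | 51.6 | 41.0 | 4.9 |
| noon | 25.0 | 54.8 | 42.7 | 1.7 |
| noon | 30.0 | 56.5 | 44.7 | 0.5 |
| noon | 40.0 | 54.8 | 44.6 | 0.8 |
| midnight | 3.00 | 19.4 | 8.1 | 60.6 |
| midnight | 10.0 | 41.2 | 29.7 | 21.3 |
| midnight | 15.0 | 48.6 | 37.1 | 12.4 |
| midnight | 25.0 | 52.2 | 44.6 | 2.4 |
| midnight | 40.0 | 54.6 | 44.4 | 0 |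

(scatter of a reading: 1 percentage point)



- share of target in target plus isomer of the product at 25 s
- share of target in target plus isomer of the product at 3.0 min
- share of target in target plus isomer of the product at 30 min
- which of target and isomer of the product there is more of at 30 min

I reckon between two extreme versions of this flask. In the first, target and isomer are in balance from the start, so the share stands still. The noon and midnight runs, with substrate readings down to 0.8% and 0% at 40.0 min, together read 55.1%. I call this the end share: the part of target plus isomer that is target once the two stop changing against each other. In the second extreme, product is fresh target with none yet turned, and the share is 100 per cent. These are thermodynamic against kinetic control.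

The real flask lies between, like a first-order lag: new target arrives while older target relaxes toward the end share. Its reagent charge lies between those of the autumn and noon runs, which read 54.5% and 55.8% at 30 min. So I commit to the end share at 30 min, with target leading. At 3.0 min I expect about the midnight reading of 70.5%, and at 25 s a share close to the second extreme.

The forecast gives 83% at 25 s, within 71% to 96%, then 67% at 3.0 min and 55% at 30 min, with target leading. It reads the runs as “target forming first, then relaxing to a roughly 55:45 mixture”. My figure at 3.0 min stands above its number, and at 25 s I lean to the high end of its range.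

The flask gives 93.8%, 70.2% and 55.2%, with target leading.

    substrate + free catalyst ⇌ free catalyst + open intermediate (K = 0.660, k = 11.0 M⁻¹ s⁻¹)
    free catalyst + open intermediate ⇌ catalyst intermediate (K = 93.0 M⁻¹, k = 46.0 M⁻¹ s⁻¹)
    reagent + catalyst intermediate → free catalyst + target (k = 17.0 M⁻¹ s⁻¹)
    target ⇌ isomer of the product (K = 0.820, k = 0.00790 s⁻¹)

At 30 min this flask holds 93.3% of the substrate charged as target plus isomer, and the end share of that is 51.4%; the flask shows 51.5% target. The neighbouring flask is the same recipe with 0.0016 M of free catalyst. There, at 30 min, 0.059% of the substrate charged is left as substrate and 0.0330% stands as open intermediate, while 0.195% of the catalyst charged is catalyst intermediate, so I take the remainder of the charge as target plus isomer, and the end share gives 55.1% target. That neighbouring flask holds 54.9% target and 45.0% isomer of the product.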